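The cross-conjugated dienone ring is an isomer of a 4-hydroxy-2-pyranone. Its ring C(OH) lying between the CH2-bearing ring carbon and the quaternary C(CH3)(geranyl), together with that quaternary carbon, correspond to lactone carbon C2 and the exocyclic CH on C6 of a pyranone. The route therefore assembles the whole methylene-bridged trimer with a racemic 6-(sec-alkyl)-4-hydroxy-2-pyranone in place of the dienone, masks its acidic OH groups as silyl ethers in the flask, and lets a chiral acyl-transfer catalyst move the acyl carbon from the ring oxygen to the side-chain carbon. That single operation closes the carbocycle and sets the only stereocentre from both enantiomers; C-acetylation of the last ring CH completes the target.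

Key step: step 7

Remark: the pyranone and trione rings are drawn as single tautomers; the quaternary carbon has the same spatial arrangement in 14, 15, 16 and 17 (its CIP label is R in 17 and S in 15 only because the acetyl group reverses the ranking of the two ring branches), and in step 7 whichever antipode of the catalyst delivers this arrangement is used.

Step 1
Reactants: 1 triacetic acid lactone (4-hydroxy-6-methyl-2H-pyran-2-one)
Product: 2 6-ethyl-4-hydroxy-2H-pyran-2-one
Conditions: LDA (2.2 equiv), THF–DMPU, −78 °C; MeI (1.0 equiv), −78 → −40 °C; aq HCl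
Reagents that add atoms: iodomethane, CI
Why: Two equivalents of LDA give the O,C-dianion, whose exocyclic carbanion is by far its most nucleophilic site, so one equivalent of iodomethane alkylates the 6-methyl group (γ-alkylation of a vinylogous-acid dianion).

Step 2
Reactants: 2 6-ethyl-4-hydroxy-2H-pyran-2-one; 3 geranyl bromide
Product: 4 rac-6-[(4E)-5,9-dimethyldeca-4,8-dien-2-yl]-4-hydroxy-2H-pyran-2-one
Conditions: LDA (2.2 equiv), THF–DMPU, −78 °C; 3 (1.05 equiv), −78 → −20 °C; aq HCl
Reagents that add atoms: none
Why: The same dianion alkylation on the 6-ethyl group, with the allylic bromide attacked in SN2 fashion at its primary carbon, installs the geranyl chain and creates the side-chain CH as a racemate, which is all the key step needs.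

Step 3
Reactants: 5 phloroglucinol
Product: 6 1-(2,4,6-trihydroxyphenyl)butan-1-one
Conditions: butanoyl chloride (1.05 equiv), AlCl3 (3.5 equiv), PhNO2–CH2Cl2, 0 → 40 °C; ice/HCl
Reagents that add atoms: butanoyl chloride, CCCC(Cl)=O
Why: Friedel–Crafts acylation of the very electron-rich ring stops after one acyl group because the aluminium-complexed aryl ketone is deactivated.

Step 4
Reactants: 6 1-(2,4,6-trihydroxyphenyl)butan-1-one; 7 3-methylbut-2-enal
Product: 8 1-(5,7-dihydroxy-2,2-dimethyl-2H-chromen-8-yl)butan-1-one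
Conditions: 7 (1.1 equiv), EDDA (20 mol %), PhMe, 100 °C
Reagents that add atoms: none
Why: Amine-catalysed domino Knoevenagel condensation/oxa-6π electrocyclization of the enal with the phloroglucinol builds the 2,2-dimethyl-2H-chromene; closure through the oxygen next to the acyl group gives the 8-acyl isomer needed, and any isomer closed through the para oxygen is removed by chromatography.

Step 5
Reactants: 8 1-(5,7-dihydroxy-2,2-dimethyl-2H-chromen-8-yl)butan-1-one; 6 1-(2,4,6-trihydroxyphenyl)butan-1-one
Product: 10 1-{3-[(8-butanoyl-5,7-dihydroxy-2,2-dimethyl-2H-chromen-6-yl)methyl]-2,4,6-trihydroxyphenyl}butan-1-one (chromene–phloroglucinol dimer), via chromene Mannich base 9 (not isolated)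
Conditions: Me2N+=CH2 I− (1.05 equiv), CH2Cl2, 0 °C → rt; evaporate; then 6 (3 equiv), NaOAc (2 equiv), 1,4-dioxane, 80 °C
Reagents that add atoms: Eschenmoser's salt (N,N-dimethylmethyleneiminium iodide), C=[N+](C)C.[I-]
Why: Mannich aminomethylation can occur only at the one free ring carbon of 8, and the ortho-hydroxybenzylamine loses dimethylamine on warming to an ortho-quinone methide that is captured by a ring carbon of 6 (Michael-type Friedel–Crafts alkylation), the excess of 6 suppressing double alkylation.

Step 6
Reactants: 10 chromene–phloroglucinol dimer; 4 rac-6-[(4E)-5,9-dimethyldeca-4,8-dien-2-yl]-4-hydroxy-2H-pyran-2-one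
Product: 12 3-{[3-butanoyl-5-[(8-butanoyl-5,7-dihydroxy-2,2-dimethyl-2H-chromen-6-yl)methyl]-2,4,6-trihydroxyphenyl]methyl}-6-[(4E)-5,9-dimethyldeca-4,8-dien-2-yl]-4-hydroxy-2H-pyran-2-one (pyranone trimer; racemic at the side-chain CH), via dimer Mannich base 11 (not isolated)
Conditions: Me2N+=CH2 I− (1.05 equiv), CH2Cl2, 0 °C → rt; evaporate; then 4 (1.5 equiv), NaOAc (2 equiv), 1,4-dioxane, 70 °C
Reagents that add atoms: Eschenmoser's salt (N,N-dimethylmethyleneiminium iodide), C=[N+](C)C.[I-]
Why: The same Mannich/ortho-quinone-methide sequence at the last free ring carbon of 10 uses C3 of the 4-hydroxy-2-pyranone, its only strongly nucleophilic carbon, as the Michael donor; every partner has a single reactive site and the geranyl alkenes never meet the iminium salt.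

Step 7
Reactants: 12 pyranone trimer (racemic at the side-chain CH)
Product: 15 (4S)-2-{[3-butanoyl-5-[(8-butanoyl-5,7-dihydroxy-2,2-dimethyl-2H-chromen-6-yl)methyl]-2,4,6-trihydroxyphenyl]methyl}-4-[(2E)-3,7-dimethylocta-2,6-dien-1-yl]-3,5-dihydroxy-4-methylcyclohexa-2,5-dien-1-one (deacetyl target), via hexakis-TMS ether 13 (not isolated), via heptakis-TMS dienone 14 (not isolated)
Conditions: BSA (10 equiv), PhMe, 40 °C; then HyperBTM (20 mol %, the enantiomer that leads to (4S)-15), iPr2NEt (1 equiv), PhMe, 40–60 °C; then citric acid, THF–H2O, rt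
Reagents that add atoms: none
Why: Proposed new method: with every OH capped as its TMS ether, so that neither the vinylogous acid nor the phenols can protonate the catalyst, the isothiourea should add to lactone carbonyl C2 of 13 and expel the C6 enol oxygen, giving an acyl-ammonium tethered to a triketide enolate; amine-shuttled proton transfer moves the enolate to the exocyclic carbon, which attacks the acyl-ammonium to form the C2–C(quaternary) bond and release the catalyst, the closest known reactions being chiral isothiourea- or PPY-catalysed Steglich-type O-to-C acyl shifts of enol esters and the base-mediated recyclization of 4-hydroxy-6-methyl-2-pyranones and enol lactones to cyclic 1,3-diones. The carbocycle closes by a 6-(enolendo)-exo-trig acyl substitution, whereas the C5 enolate could close only a four-membered ring or return to the pyranone, so the productive path drains the equilibrium (Curtin–Hammett). The side-chain carbon is planar in the reacting enolate, so both enantiomers of 12 pass through the same intermediate, and the quaternary stereocentre is set by the stereocentres of the catalyst held on the acyl carbon, which must tell the enolate face flanked by methyl from the one flanked by CH2-geranyl. Site selectivity is secured by ring size and by the fully substituted aryl rings, which offer no carbon nucleophile, and an aryl ester formed by silyl–acyl exchange at a neighbouring phenol oxygen stays an acyl donor for the catalyst. Excess BSA caps the enol of the product as 14, so the acidic trione cannot stop turnover, and mild acid then strips all silyl groups to give 15.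

Step 8
Reactants: 15 deacetyl target
Product: 17 (4R)-2-acetyl-6-{[3-butanoyl-5-[(8-butanoyl-5,7-dihydroxy-2,2-dimethyl-2H-chromen-6-yl)methyl]-2,4,6-trihydroxyphenyl]methyl}-4-[(2E)-3,7-dimethylocta-2,6-dien-1-yl]-3,5-dihydroxy-4-methylcyclohexa-2,5-dien-1-one (target CNP0103039.1), via enol acetate 16 (not isolated)
Conditions: Ac2O (1.1 equiv), Et3N (1.2 equiv), DMAP (0.3 equiv), CH2Cl2, 0 °C → rt; then MeOH, rt; dilute HCl work-up
Reagents that add atoms: acetic anhydride, CC(=O)OC(C)=O
Why: Triethylamine deprotonates the vinylogous-acid enol of the trione ring selectively, enol acetate 16 forms and DMAP relays its acetyl group to the only ring CH (O-acylation followed by DMAP-mediated O-to-C acyl migration, as used for 2-acylcyclohexane-1,3-diones); the chelated C-acetyl trione anion is the thermodynamic sink, acetyl groups that stray to phenols are returned through the acetylpyridinium because the aryl rings have no free carbon, and the quaternary stereocentre is not touched.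

Compound list
1 | triacetic acid lactone (4-hydroxy-6-methyl-2H-pyran-2-one) | CC1=CC(O)=CC(=O)O1 | starting material
2 | 6-ethyl-4-hydroxy-2H-pyran-2-one | CCC1=CC(O)=CC(=O)O1 | intermediate
3 | geranyl bromide, (2E)-1-bromo-3,7-dimethylocta-2,6-diene | BrC/C=C(\C)CCC=C(C)C | starting material
4 | rac-6-[(4E)-5,9-dimethyldeca-4,8-dien-2-yl]-4-hydroxy-2H-pyran-2-one | CC(C/C=C(\C)CCC=C(C)C)C1=CC(O)=CC(=O)O1 | intermediate
5 | phloroglucinol | Oc1cc(O)cc(O)c1 | starting material
6 | 1-(2,4,6-trihydroxyphenyl)butan-1-one | CCCC(=O)c1c(O)cc(O)cc1O | intermediate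
7 | 3-methylbut-2-enal | CC(C)=CC=O | starting material
8 | 1-(5,7-dihydroxy-2,2-dimethyl-2H-chromen-8-yl)butan-1-one | CCCC(=O)c1c(O)cc(O)c2c1OC(C)(C)C=C2 | intermediate
9 | 1-{6-[(dimethylamino)methyl]-5,7-dihydroxy-2,2-dimethyl-2H-chromen-8-yl}butan-1-one (chromene Mannich base) | CCCC(=O)c1c(O)c(CN(C)C)c(O)c2c1OC(C)(C)C=C2 | intermediate (not isolated)
10 | 1-{3-[(8-butanoyl-5,7-dihydroxy-2,2-dimethyl-2H-chromen-6-yl)methyl]-2,4,6-trihydroxyphenyl}butan-1-one (dimer) | CCCC(=O)c1c(O)cc(O)c(Cc2c(O)c3c(c(C(=O)CCC)c2O)OC(C)(C)C=C3)c1O | intermediate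
11 | 1-{3-[(8-butanoyl-5,7-dihydroxy-2,2-dimethyl-2H-chromen-6-yl)methyl]-5-[(dimethylamino)methyl]-2,4,6-trihydroxyphenyl}butan-1-one (dimer Mannich base) | CCCC(=O)c1c(O)c(CN(C)C)c(O)c(Cc2c(O)c3c(c(C(=O)CCC)c2O)OC(C)(C)C=C3)c1O | intermediate (not isolated)
12 | 3-{[3-butanoyl-5-[(8-butanoyl-5,7-dihydroxy-2,2-dimethyl-2H-chromen-6-yl)methyl]-2,4,6-trihydroxyphenyl]methyl}-6-[(4E)-5,9-dimethyldeca-4,8-dien-2-yl]-4-hydroxy-2H-pyran-2-one, racemic at the side-chain CH (key-step precursor) | CCCC(=O)c1c(O)c(CC2=C(O)C=C(C(C)C/C=C(\C)CCC=C(C)C)OC2=O)c(O)c(Cc2c(O)c3c(c(C(=O)CCC)c2O)OC(C)(C)C=C3)c1O | intermediate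
13 | hexakis(trimethylsilyl) ether of 12 (five aryl OTMS, pyranone 4-OTMS) | CCCC(=O)c1c(O[Si](C)(C)C)c(CC2=C(O[Si](C)(C)C)C=C(C(C)C/C=C(\C)CCC=C(C)C)OC2=O)c(O[Si](C)(C)C)c(Cc2c(O[Si](C)(C)C)c3c(c(C(=O)CCC)c2O[Si](C)(C)C)OC(C)(C)C=C3)c1O[Si](C)(C)C | intermediate (not isolated)
14 | heptakis(trimethylsilyl) derivative of 15 (five aryl OTMS, two silyl enol ethers on the carbocycle, quaternary carbon as in 15) | CCCC(=O)c1c(O[Si](C)(C)C)c(CC=2C(=O)[C@@](C)(C/C=C(\C)CCC=C(C)C)C(O[Si](C)(C)C)=CC=2O[Si](C)(C)C)c(O[Si](C)(C)C)c(Cc2c(O[Si](C)(C)C)c3c(c(C(=O)CCC)c2O[Si](C)(C)C)OC(C)(C)C=C3)c1O[Si](C)(C)C | intermediate (not isolated)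
15 | (4S)-2-{[3-butanoyl-5-[(8-butanoyl-5,7-dihydroxy-2,2-dimethyl-2H-chromen-6-yl)methyl]-2,4,6-trihydroxyphenyl]methyl}-4-[(2E)-3,7-dimethylocta-2,6-dien-1-yl]-3,5-dihydroxy-4-methylcyclohexa-2,5-dien-1-one (deacetyl target) | CCCC(=O)c1c(O)c(CC2=C(O)[C@@](C)(C/C=C(\C)CCC=C(C)C)C(O)=CC2=O)c(O)c(Cc2c(O)c3c(c(C(=O)CCC)c2O)OC(C)(C)C=C3)c1O | intermediate
16 | enol acetate of 15 at the ring oxygen next to the ring CH, quaternary carbon unchanged | CCCC(=O)c1c(O)c(CC2=C(O)[C@@](C)(C/C=C(\C)CCC=C(C)C)C(=O)C=C2OC(C)=O)c(O)c(Cc2c(O)c3c(c(C(=O)CCC)c2O)OC(C)(C)C=C3)c1O | intermediate (not isolated)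
17 | (4R)-2-acetyl-6-{[3-butanoyl-5-[(8-butanoyl-5,7-dihydroxy-2,2-dimethyl-2H-chromen-6-yl)methyl]-2,4,6-trihydroxyphenyl]methyl}-4-[(2E)-3,7-dimethylocta-2,6-dien-1-yl]-3,5-dihydroxy-4-methylcyclohexa-2,5-dien-1-one (CNP0103039.1) | CCCC(=O)c1c(O)c(CC2=C(O)[C@@](C)(C/C=C(\C)CCC=C(C)C)C(O)=C(C(C)=O)C2=O)c(O)c(Cc2c(O)c3c(c(C(=O)CCC)c2O)OC(C)(C)C=C3)c1O | target

Total step count: 8
Longest linear sequence: 6 steps (5 → 6 → 8 → 10 → 12 → 15 → 17; steps 3 to 8)

Steps most likely to fail

1. Step 7 (the step labelled as a proposed new method). The lactone may resist opening by the catalyst, the proton relay to the exocyclic enolate may be too slow, or the catalyst may fail to tell the methyl-flanked from the CH2-flanked enolate face, so that conversion or enantioselectivity is poor. The fallback uses known chemistry only, sets out from geranyl bromide 3 and dimer 10, and returns at target 17. Commercial 1-(2,4,6-trihydroxy-3-methylphenyl)ethan-1-one F1 is C-geranylated with 3 at its methyl-bearing ring carbon (NaOMe, MeOH, 0 °C; alkylative dearomatization of an acylphloroglucinol). This should give racemic 2-acetyl-4-[(2E)-3,7-dimethylocta-2,6-dien-1-yl]-3,5-dihydroxy-4-methylcyclohexa-2,5-dien-1-one F2, which is separated from ring-geranylated aromatic isomers. Preparative HPLC on a chiral stationary phase then provides its (R)-enantiomer F3. The one ring CH of F3 is finally joined to the quinone methide generated from dimer Mannich base 11 (made from 10 as in step 6; NaOAc, dioxane, 70 °C), which should give 17 with the acetyl group already in place.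

2. Step 4. Ring closure through the wrong phenol oxygen, or a second annulation, may erode the supply of the 8-acyl chromene. The fallback sets out from 6 and returns at 8. Compound 6 is converted with MOMCl/iPr2NEt into 1-[2-hydroxy-4,6-bis(methoxymethoxy)phenyl]butan-1-one F4, in which only the chelated oxygen next to the acyl group is free. O-Alkylation with 3-chloro-3-methylbut-1-yne (DBU, CuCl2 cat., MeCN) should give the aryl 1,1-dimethylpropargyl ether 1-[2,4-bis(methoxymethoxy)-6-(2-methylbut-3-yn-2-yloxy)phenyl]butan-1-one F5. Heating (PhNEt2, 140 °C) induces aromatic Claisen rearrangement, 1,5-hydrogen shift and oxa-6π closure to 1-[5,7-bis(methoxymethoxy)-2,2-dimethyl-2H-chromen-8-yl]butan-1-one F6, whose ring oxygen can only be the one next to the acyl group. HCl/MeOH removes the MOM groups to give 8.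

3. Step 6. The quinone methide from 11 needs heat, and under these conditions the existing diarylmethane bridge may exchange by retro-Michael cleavage (bridge scrambling), or capture by the pyranone may be incomplete. The fallback sets out from 4 and 10 and returns at 12, with the roles of the partners reversed. Pyranone 4 is aminomethylated at C3 with Eschenmoser's salt to the vinylogous-acid Mannich base 3-[(dimethylamino)methyl]-6-[(4E)-5,9-dimethyldeca-4,8-dien-2-yl]-4-hydroxy-2H-pyran-2-one F7. F7 loses dimethylamine near room temperature to a 3-methylenepyran-2,4-dione, which is trapped by the free ring carbon of 10 (NaOAc, dioxane, 25–40 °C) to give 12 without heating the dimer.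

Further compounds
F1 | step 7 | 1-(2,4,6-trihydroxy-3-methylphenyl)ethan-1-one | CC(=O)c1c(O)cc(O)c(C)c1O
F2 | step 7 | rac-2-acetyl-4-[(2E)-3,7-dimethylocta-2,6-dien-1-yl]-3,5-dihydroxy-4-methylcyclohexa-2,5-dien-1-one | CC(=O)C1=C(O)C(C)(C/C=C(\C)CCC=C(C)C)C(O)=CC1=O
F3 | step 7 | (4R)-2-acetyl-4-[(2E)-3,7-dimethylocta-2,6-dien-1-yl]-3,5-dihydroxy-4-methylcyclohexa-2,5-dien-1-one | CC(=O)C1=C(O)[C@](C)(C/C=C(\C)CCC=C(C)C)C(O)=CC1=O
F4 | step 4 | 1-[2-hydroxy-4,6-bis(methoxymethoxy)phenyl]butan-1-one | CCCC(=O)c1c(O)cc(OCOC)cc1OCOC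
F5 | step 4 | 1-[2,4-bis(methoxymethoxy)-6-(2-methylbut-3-yn-2-yloxy)phenyl]butan-1-one | CCCC(=O)c1c(OC(C)(C)C#C)cc(OCOC)cc1OCOC
F6 | step 4 | 1-[5,7-bis(methoxymethoxy)-2,2-dimethyl-2H-chromen-8-yl]butan-1-one | CCCC(=O)c1c(OCOC)cc(OCOC)c2c1OC(C)(C)C=C2
F7 | step 6 | 3-[(dimethylamino)methyl]-6-[(4E)-5,9-dimethyldeca-4,8-dien-2-yl]-4-hydroxy-2H-pyran-2-one (racemic) | CC(C/C=C(\C)CCC=C(C)C)C1=CC(O)=C(CN(C)C)C(=O)O1
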